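## Retrosynthetic overview

1. The benzene ring and the whole isoprenoid skeleton are bought: 2-bromo-3-methylbenzaldehyde 1 (used as its tritylhydrazone 2) and (E)-geranylacetone 3 (used as its (R)-epoxide 4, which carries the only stereocenter).
2. Key disconnection, C3–C4 of the chroman: the lithiated hydrazone (azo anion 5), a traceless acyl-anion equivalent, opens 4 at its CH2, joining two carbons that are both normally electrophilic. The diazene 6 then loses N2 and leaves C4 as CH2 in bromo alcohol 7.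
3. Ring formation: only the pyran ring is built, by Pd-catalysed aryl C–O closure of 7 to chroman 8; the C2–O bond is never broken.
4. End game without protecting groups: allylic oxidation of the terminal (E)-methyl of 8 (alcohol 9, enal 10), Pinnick oxidation to acid 11, then sterically controlled C6–H borylation (12, 13) and oxidation to the target 14.

Assumption: the (R)-binaphthoxide La/Li catalyst is taken to give the (R)-epoxide 4; should it give the (S)-epoxide, the mirror-image catalyst is used and nothing else changes.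

## Route

Step 1
Reactants: 1 2-bromo-3-methylbenzaldehyde
Product: 2 (E)-2-bromo-3-methylbenzaldehyde N-tritylhydrazone
Conditions: Ph3CNHNH2, EtOH, rt
Reagents that add atoms: tritylhydrazine, NNC(c1ccccc1)(c1ccccc1)c1ccccc1
Why: Hydrazone condensation of an unhindered aryl aldehyde is fast and gives the crystalline E hydrazone, whose trityl group later blocks nitrogen.

Step 2
Reactants: 3 (E)-geranylacetone
Product: 4 (2R)-2-[(3E)-4,8-dimethylnona-3,7-dien-1-yl]-2-methyloxirane
Conditions: Me3S(O)I, NaH, THF (ylide preformed); 3, LaLi3[(R)-binaphthoxide]3 (5 mol%), [2,4,6-(MeO)3C6H2]3P=O (5 mol%), MS 5 Å, THF, rt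
Reagents that add atoms: trimethylsulfoxonium iodide (CH2 through its ylide), C[S+](C)(C)=O.[I-]
Why: Catalytic asymmetric Corey–Chaykovsky epoxidation, in which the La/Li binaphthoxide complex binds the methyl ketone and the sulfoxonium ylide and tells methyl from the long alkyl arm (about 90–96% ee is usual for methyl alkyl ketones), sets the R stereocenter while the isolated alkenes stay untouched.

Step 3
Reactants: 2 (E)-2-bromo-3-methylbenzaldehyde N-tritylhydrazone; 4 (2R)-2-[(3E)-4,8-dimethylnona-3,7-dien-1-yl]-2-methyloxirane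
Product: 7 (3R,6E)-1-(2-bromo-3-methylphenyl)-3,7,11-trimethyldodeca-6,10-dien-3-ol, via lithium azo anion 5 (not isolated), via trityl diazene alkoxide 6 (not isolated)
Conditions: LiN(iPr)2, THF, −78 °C; 4, DMPU, −78 → −10 °C; EtSH, −10 °C → rt
Reagents that add atoms: none
Why: Proposed new method: N-deprotonation gives a 2,3-diazaallyl (azo) anion whose nitrogen end is blocked by trityl, so it should open epoxide 4 through carbon by SN2 attack at the CH2 (the C–O bond of the stereocenter is untouched, R retained), and the resulting benzyl trityl diazene loses N2 by homolysis with the thiol capping the benzylic radical, leaving C4 as CH2; the closest known reactions are the C-alkylation of lithiated aldehyde tritylhydrazones by alkyl halides and carbonyl compounds followed by loss of N2 (reductive C–C bond formation) and the Corey–Seebach opening of epoxides by lithiated dithianes.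

Step 4
Reactants: 7 (3R,6E)-1-(2-bromo-3-methylphenyl)-3,7,11-trimethyldodeca-6,10-dien-3-ol
Product: 8 (2R)-2-[(3E)-4,8-dimethylnona-3,7-dien-1-yl]-2,8-dimethyl-3,4-dihydro-2H-chromene
Conditions: Pd(OAc)2 (3 mol%), 2-(di-tert-butylphosphino)-1,1'-binaphthyl (4 mol%), Cs2CO3, toluene, 80 °C
Reagents that add atoms: none
Why: Buchwald-type intramolecular Pd-catalysed C–O coupling (oxidative addition, binding of a tertiary alkoxide that cannot undergo β-hydride elimination, C–O reductive elimination) closes the six-membered ring without touching the C2–O bond, so the R configuration is kept.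

Step 5
Reactants: 8 (2R)-2-[(3E)-4,8-dimethylnona-3,7-dien-1-yl]-2,8-dimethyl-3,4-dihydro-2H-chromene
Product: 10 (2E,6E)-9-[(2R)-2,8-dimethyl-3,4-dihydro-2H-chromen-2-yl]-2,6-dimethylnona-2,6-dienal, via allylic alcohol 9 (not isolated)
Conditions: SeO2 (0.3 equiv), tBuOOH, salicylic acid (cat.), CH2Cl2, 0 °C → rt; then MnO2, CH2Cl2, rt
Reagents that add atoms: selenium dioxide, O=[Se]=O; tert-butyl hydroperoxide, CC(C)(C)OO
Why: Riley allylic oxidation (ene reaction then [2,3]-sigmatropic shift) attacks the (E)-methyl of the terminal gem-dimethyl alkene in preference to the internal alkene, as in geranyl and farnesyl chains, and MnO2 then converges the alcohol/aldehyde mixture on the (E)-enal.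

Step 6
Reactants: 10 (2E,6E)-9-[(2R)-2,8-dimethyl-3,4-dihydro-2H-chromen-2-yl]-2,6-dimethylnona-2,6-dienal
Product: 11 (2E,6E)-9-[(2R)-2,8-dimethyl-3,4-dihydro-2H-chromen-2-yl]-2,6-dimethylnona-2,6-dienoic acid
Conditions: NaClO2, NaH2PO4, 2-methyl-2-butene, tBuOH/H2O, rt
Reagents that add atoms: sodium chlorite, [Na+].[O-]Cl=O
Why: Pinnick oxidation converts the enal into the acid without isomerising the E double bond, with 2-methyl-2-butene scavenging HOCl so that the other alkenes and the arene are spared.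

Step 7
Reactants: 11 (2E,6E)-9-[(2R)-2,8-dimethyl-3,4-dihydro-2H-chromen-2-yl]-2,6-dimethylnona-2,6-dienoic acid
Product: 14 (2E,6E)-9-[(2R)-6-hydroxy-2,8-dimethyl-3,4-dihydro-2H-chromen-2-yl]-2,6-dimethylnona-2,6-dienoic acid, via boryl ester 12 (not isolated), via aryl boronate 13 (not isolated)
Conditions: [Ir(OMe)(cod)]2 (2 mol%), 4,4'-di-tert-butyl-2,2'-bipyridine (4 mol%), HBpin, B2pin2, THF, rt → 60 °C; then NaBO3·4H2O, THF/H2O, rt
Reagents that add atoms: sodium perborate, [Na+].[O-]OB=O
Why: Iridium-catalysed, sterically controlled arene C–H borylation (the acid is first masked in the flask as its boryl ester) occurs only at C6, the one ring C–H with no ortho substituent, and perborate oxidation of the aryl boronate with hydrolysis of the boryl ester gives the 6-hydroxy group para to the ring oxygen without touching the stereocenter.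

## Compound list

1 | 2-bromo-3-methylbenzaldehyde | Cc1cccc(C=O)c1Br | starting material
2 | (E)-2-bromo-3-methylbenzaldehyde N-tritylhydrazone | Cc1cccc(/C=N/NC(c2ccccc2)(c2ccccc2)c2ccccc2)c1Br | intermediate
3 | (E)-geranylacetone, (5E)-6,10-dimethylundeca-5,9-dien-2-one | CC(=O)CC/C=C(\C)CCC=C(C)C | starting material
4 | (2R)-2-[(3E)-4,8-dimethylnona-3,7-dien-1-yl]-2-methyloxirane | C[C@@]1(CC/C=C(\C)CCC=C(C)C)CO1 | intermediate
5 | lithium salt of 2 (azo anion) | [Li+].Cc1cccc(/C=N/[N-]C(c2ccccc2)(c2ccccc2)c2ccccc2)c1Br | intermediate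
6 | lithium (3R,6E)-1-(2-bromo-3-methylphenyl)-3,7,11-trimethyl-1-(trityldiazenyl)dodeca-6,10-dien-3-olate (both C1 epimers) | [Li+].C[C@]([O-])(CC(N=NC(c1ccccc1)(c1ccccc1)c1ccccc1)c1cccc(C)c1Br)CC/C=C(\C)CCC=C(C)C | intermediate
7 | (3R,6E)-1-(2-bromo-3-methylphenyl)-3,7,11-trimethyldodeca-6,10-dien-3-ol | C[C@](O)(CCc1cccc(C)c1Br)CC/C=C(\C)CCC=C(C)C | intermediate
8 | (2R)-2-[(3E)-4,8-dimethylnona-3,7-dien-1-yl]-2,8-dimethyl-3,4-dihydro-2H-chromene | C/C(=C\CC[C@]1(C)CCc2cccc(C)c2O1)CCC=C(C)C | intermediate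
9 | (2E,6E)-9-[(2R)-2,8-dimethyl-3,4-dihydro-2H-chromen-2-yl]-2,6-dimethylnona-2,6-dien-1-ol | C/C(=C\CC[C@]1(C)CCc2cccc(C)c2O1)CC/C=C(\C)CO | intermediate
10 | (2E,6E)-9-[(2R)-2,8-dimethyl-3,4-dihydro-2H-chromen-2-yl]-2,6-dimethylnona-2,6-dienal | C/C(=C\CC[C@]1(C)CCc2cccc(C)c2O1)CC/C=C(\C)C=O | intermediate
11 | (2E,6E)-9-[(2R)-2,8-dimethyl-3,4-dihydro-2H-chromen-2-yl]-2,6-dimethylnona-2,6-dienoic acid | C/C(=C\CC[C@]1(C)CCc2cccc(C)c2O1)CC/C=C(\C)C(=O)O | intermediate
12 | 4,4,5,5-tetramethyl-1,3,2-dioxaborolan-2-yl ester of 11 | C/C(=C\CC[C@]1(C)CCc2cccc(C)c2O1)CC/C=C(\C)C(=O)OB1OC(C)(C)C(C)(C)O1 | intermediate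
13 | boryl ester 12 carrying a 4,4,5,5-tetramethyl-1,3,2-dioxaborolan-2-yl group at chroman C6 | C/C(=C\CC[C@]1(C)CCc2cc(B3OC(C)(C)C(C)(C)O3)cc(C)c2O1)CC/C=C(\C)C(=O)OB1OC(C)(C)C(C)(C)O1 | intermediate
14 | (2E,6E)-9-[(2R)-6-hydroxy-2,8-dimethyl-3,4-dihydro-2H-chromen-2-yl]-2,6-dimethylnona-2,6-dienoic acid | C/C(=C\CC[C@]1(C)CCc2cc(O)cc(C)c2O1)CC/C=C(\C)C(=O)O | target

## Step count and risks

Total steps: 7 (step 5 is one telescoped operation). Longest linear sequence: 6 steps (1 → 2 → 7 → 8 → 10 → 11 → 14; the branch from 3 through 4 is equally long).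

**Step 3 (most likely to fail).** Epoxides are an untested electrophile for the azo anion, and attack is at a CH2 next to a quaternary carbon. The alkoxide formed could tautomerise the diazene to a hydrazone before N2 is lost. Thiyl radicals could also erode the E geometry of the chain alkenes.

The fallback keeps the same polarity reversal with the classical carrier; it sets out from 1 and 4 and comes back at 8, one step longer. Aldehyde 1 with propane-1,3-dithiol and BF3·OEt2 in CH2Cl2 gives 2-(2-bromo-3-methylphenyl)-1,3-dithiane F1. LiN(iPr)2 in THF at −78 °C (an alkyllithium would exchange the bromide) gives 2-(2-bromo-3-methylphenyl)-2-lithio-1,3-dithiane F2. This opens 4 in THF/DMPU (−78 → 0 °C) to (2R,5E)-1-[2-(2-bromo-3-methylphenyl)-1,3-dithian-2-yl]-2,6,10-trimethylundeca-5,9-dien-2-ol F3. The C–O closure under the conditions of step 4 gives (2R)-2-[(3E)-4,8-dimethylnona-3,7-dien-1-yl]-2,8-dimethylspiro[chromane-4,2'-[1,3]dithiane] F4. Li in NH3/THF at −78 °C then cleaves both benzylic C–S bonds without touching the trisubstituted alkenes and returns the route at 8.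

**Step 7.** The arene borylation is run on a substrate with a free acid and a conjugated alkene; HBpin could reduce or hydroborate the enoate, or the masked acid could slow the catalyst.

The fallback moves the hydroxylation forward; it sets out from 8 and comes back at 14, three steps longer. Chroman 8, which has no acid or enoate, is borylated with [Ir(OMe)(cod)]2, 4,4'-di-tert-butyl-2,2'-bipyridine and B2pin2 to 2-[(2R)-2-[(3E)-4,8-dimethylnona-3,7-dien-1-yl]-2,8-dimethyl-3,4-dihydro-2H-chromen-6-yl]-4,4,5,5-tetramethyl-1,3,2-dioxaborolane F5. NaBO3·4H2O gives (2R)-2-[(3E)-4,8-dimethylnona-3,7-dien-1-yl]-2,8-dimethyl-3,4-dihydro-2H-chromen-6-ol F6. TBSCl and imidazole give its tert-butyldimethylsilyl ether F7. SeO2/tBuOOH then MnO2 lead through the silyl ether allylic alcohol F8 to the silyl ether enal F9. Pinnick oxidation gives the silyl ether acid F10, and Bu4NF releases 14.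

**Step 5.** Selectivity for the terminal (E)-methyl over the allylic positions of the internal alkene is only moderate, and the alcohol/aldehyde mixture lowers the yield.

The fallback replaces C–H oxidation by olefin metathesis; it sets out from 8 and comes back at 10. Cross-metathesis of 8 with excess methacrolein, using the second-generation Hoveyda–Grubbs catalyst RuCl2(H2IMes)(=CH-C6H4-2-OiPr) in CH2Cl2 at 40 °C, exchanges the terminal isopropylidene for the (E)-2-methylenal directly. The more hindered internal alkene is expected to stay out. This fallback makes no new compound (F0).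

## Further compounds

F1 | step 3 | 2-(2-bromo-3-methylphenyl)-1,3-dithiane | Cc1cccc(C2SCCCS2)c1Br
F2 | step 3 | 2-(2-bromo-3-methylphenyl)-2-lithio-1,3-dithiane | [Li+].Cc1cccc([C-]2SCCCS2)c1Br
F3 | step 3 | (2R,5E)-1-[2-(2-bromo-3-methylphenyl)-1,3-dithian-2-yl]-2,6,10-trimethylundeca-5,9-dien-2-ol | C[C@](O)(CC1(SCCCS1)c1cccc(C)c1Br)CC/C=C(\C)CCC=C(C)C
F4 | step 3 | (2R)-2-[(3E)-4,8-dimethylnona-3,7-dien-1-yl]-2,8-dimethylspiro[chromane-4,2'-[1,3]dithiane] | C/C(=C\CC[C@]1(C)CC2(SCCCS2)c2cccc(C)c2O1)CCC=C(C)C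
F5 | step 7 | 2-[(2R)-2-[(3E)-4,8-dimethylnona-3,7-dien-1-yl]-2,8-dimethyl-3,4-dihydro-2H-chromen-6-yl]-4,4,5,5-tetramethyl-1,3,2-dioxaborolane | C/C(=C\CC[C@]1(C)CCc2cc(B3OC(C)(C)C(C)(C)O3)cc(C)c2O1)CCC=C(C)C
F6 | step 7 | (2R)-2-[(3E)-4,8-dimethylnona-3,7-dien-1-yl]-2,8-dimethyl-3,4-dihydro-2H-chromen-6-ol | C/C(=C\CC[C@]1(C)CCc2cc(O)cc(C)c2O1)CCC=C(C)C
F7 | step 7 | tert-butyldimethylsilyl ether of F6 | C/C(=C\CC[C@]1(C)CCc2cc(O[Si](C)(C)C(C)(C)C)cc(C)c2O1)CCC=C(C)C
F8 | step 7 | (2E,6E)-9-[(2R)-6-(tert-butyldimethylsilyloxy)-2,8-dimethyl-3,4-dihydro-2H-chromen-2-yl]-2,6-dimethylnona-2,6-dien-1-ol | C/C(=C\CC[C@]1(C)CCc2cc(O[Si](C)(C)C(C)(C)C)cc(C)c2O1)CC/C=C(\C)CO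
F9 | step 7 | (2E,6E)-9-[(2R)-6-(tert-butyldimethylsilyloxy)-2,8-dimethyl-3,4-dihydro-2H-chromen-2-yl]-2,6-dimethylnona-2,6-dienal | C/C(=C\CC[C@]1(C)CCc2cc(O[Si](C)(C)C(C)(C)C)cc(C)c2O1)CC/C=C(\C)C=O
F10 | step 7 | (2E,6E)-9-[(2R)-6-(tert-butyldimethylsilyloxy)-2,8-dimethyl-3,4-dihydro-2H-chromen-2-yl]-2,6-dimethylnona-2,6-dienoic acid | C/C(=C\CC[C@]1(C)CCc2cc(O[Si](C)(C)C(C)(C)C)cc(C)c2O1)CC/C=C(\C)C(=O)O
F0 | step 5 | none | none
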